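Readings and results come from a simulation for substances that don't exist; scatter was added.

How much Imd is still there at the end of cedar and of maple, when the summer run was read up to 50.0 s?

| flask | Sub | remark | time |
|---|---|---|---|
| summer | 0.30 M | run made earlier |  |
| cedar | 0.20 M |  | 3.0 min |
| maple | 0.20 M |  | 5.0 min |

summer run (percent of the Sub charged)

| time / s | Imd / % | Tgt / % |
|---|---|---|
| 10.0 | 70 | 2 |
| 20.0 | 86 | 3 |
| 40.0 | 88 | 8 |
| 50.0 | 87 | 9 |

(each reading ± 1.5 percentage points)

- a reading or a percentage of Tgt counts all its forms, free or not

- which one finishes higher in amount of Imd, in percent of the Sub charged ("neither" within 2 percentage points) (cedar / maple / neither)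
- amount of Imd at the end, in percent of the Sub charged, cedar
- amount of Imd at the end, in percent of the Sub charged, maple

The reckoning made here rests on two times from the summer run. The formation time τ_f is the mean moment at which Imd is born: at 10.0 s the readings leave 28.0% as Sub by difference, so first-order decay gives τ_f = 7.86 s. The loss time τ_L, the time in which formed Imd falls by a factor e, comes from the deficit of Imd, not from the rise of Tgt. At 50.0 s Imd lacks 13.0% of the charge while Tgt holds 9%. Counting the age of Imd from τ_f gives τ_L = 5.04 min, 38.5 times τ_f. Because τ_L is so much longer, the formation curve can be replaced by a single birth at its mean, at an error near 0.0338% of the Imd. The share of Imd is then exp(−(t−τ_f)/τ_L). First order is assumed, and that deficit carries a scatter of 1.5 percentage points. This gives 56.6% for cedar and 38.1% for maple.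

The forecast chose cedar, with 67% (54% to 80%) for cedar and 53% (33% to 71%) for maple, from “Tgt grows slowly, at about 0.17–0.2% per second”. Both values stand higher than those reckoned here.

Cedar ends higher, at 55.9% against 37.2% for maple.

    Tgt → Sid (k = 0.0120 /s)
    Sub → Imd (k = 0.120 /s)
    Sub + Tgt ⇌ Imd2, settled at all times (K = 22.0 /M)
    Imd → Tgt (k = 0.00340 /s)

The same τ_L, applied to the cedar charge read at 12 min, gives 9.49% of Imd. That neighbouring flask holds 8.91%, with Sid at 87.6%.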